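**Retrosynthetic overview**

- The pyran-4-one ring (O1–C2=C3–C4=O) is opened at O1–C2 to an o-hydroxyaryl 1,3-diketone. The carbonyl that becomes ring carbon C2 lies two CH2 groups away from the 3-hydroxy-4-methoxyphenyl ring.
- Enabling feature: C2 of the pyranone ring is at the ketone oxidation level, so the unit aryl–CH2–CH2–C2(=O) is the redox isomer of an aryl iodide plus a vinyl carbinol CH2=CH–CH(OH)–. The aryl C–CH2 bond is therefore cut to 5-iodo-2-methoxyphenol and the acrolein aldol of 2'-hydroxy-4',5'-dimethoxyacetophenone. A Heck arylation with redox relay makes that bond, both CH2 groups and the C2 carbonyl at once, and acid in the same flask closes the ring.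
- The vinyl carbinol comes from the acetophenone dianion and acrolein. The aryl iodide comes from 5-amino-2-methoxyphenol by iodo-dediazoniation.
- Ring order: both benzene rings are bought. The pyranone ring is the only ring formed, and it is formed last, in the key step.

Key step: step 3

Remark: compound 4 is made and used as the racemate, because its only stereocentre becomes the sp2 ring carbon C2 of the target, which has no stereocentre. Compounds 1, 2 and 5 are taken as commercial, and LDA is used as the commercial solution.

**Route**

Step 1
Reactants: 1 1-(2-hydroxy-4,5-dimethoxyphenyl)ethan-1-one; 2 acrolein (prop-2-enal)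
Product: 4 rac-3-hydroxy-1-(2-hydroxy-4,5-dimethoxyphenyl)pent-4-en-1-one, via dilithium phenoxide-enolate dianion 3 (not isolated)
Conditions: LDA (2.2 equiv), THF, −78 → −20 °C; acrolein (1.2 equiv), −78 °C; AcOH, −78 °C
Reagents that add atoms: none
Why: In this directed (crossed) aldol addition the kinetically formed lithium enolate of the dianion should add 1,2 to acrolein at −78 °C, and the cold acetic acid quench should prevent retro-aldol cleavage and dehydration; the new carbinol centre forms as a racemate, which is acceptable because step 3 destroys it.

Step 2
Reactants: 5 5-amino-2-methoxyphenol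
Product: 7 5-iodo-2-methoxyphenol, via 3-hydroxy-4-methoxybenzenediazonium hydrogensulfate 6 (not isolated)
Conditions: NaNO2, 2 M aq. H2SO4, 0 °C; then KI, H2O, 0 °C → rt
Reagents that add atoms: potassium iodide, [K+].[I-]
Why: In this Sandmeyer-type iodo-dediazoniation, diazotisation in strong acid (which suppresses azo coupling of the phenol ring) and copper-free displacement of N2 by iodide should place iodine on the carbon para to OMe and meta to OH that carried the amino group.

Step 3
Reactants: 4 rac-3-hydroxy-1-(2-hydroxy-4,5-dimethoxyphenyl)pent-4-en-1-one; 7 5-iodo-2-methoxyphenol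
Product: 9 2-[2-(3-hydroxy-4-methoxyphenyl)ethyl]-6,7-dimethoxy-4H-chromen-4-one (target), via open-chain 1,3-diketone 8 (not isolated)
Conditions: Pd(OAc)2 (5 mol %), Bu4NCl (1 equiv), NaHCO3 (2.5 equiv), DMF, 45 °C; then conc. HCl, MeOH, 65 °C (same flask)
Reagents that add atoms: none
Why: Pd(0) inserts into the C–I bond of 7, the aryl–Pd species adds syn across the vinyl group of 4 with the aryl group on the unsubstituted terminal carbon, and the secondary alkyl–Pd then loses the carbinol hydrogen by syn β-hydride elimination, so the double bond is relayed into an enol that tautomerises to the ketone and the aryl–CH2 bond, both CH2 groups and the C2 carbonyl of diketone 8 arise together; acid then adds the phenol oxygen to that carbonyl and expels water. The closest known reaction type is the Heck arylation of secondary allylic alcohols to β-aryl ketones under ligand-free phase-transfer conditions (Pd(OAc)2/Bu4NCl/NaHCO3), followed by the classical acid cyclodehydration of o-hydroxyaryl 1,3-diketones that finishes Baker–Venkataraman chromone syntheses. The pyran-4-one ring is the only ring closed, at O1–C2, by 6-exo-trig attack of the phenol oxygen on the ketone carbon and dehydration. No stereocentre is created, and the racemic carbinol centre of 4 is erased when it becomes C2. The step needs terminal regioselectivity of insertion, secured by the monosubstituted alkene, and β-hydride elimination toward the carbinol instead of the benzylic CH2, secured by the hydroxyl group and the chloride/bicarbonate medium, which is known to favour the carbonyl product. It also needs the β-hydroxy ketone to outlive the coupling, which the weak base and the low temperature allowed by an aryl iodide should secure, while the two free phenols and the methyl ethers should be inert to both stages.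

**Compound list**

1 | 1-(2-hydroxy-4,5-dimethoxyphenyl)ethan-1-one (2'-hydroxy-4',5'-dimethoxyacetophenone) | CC(=O)c1cc(OC)c(OC)cc1O | starting material
2 | acrolein (prop-2-enal) | C=CC=O | starting material
3 | dilithium phenoxide-enolate dianion of 1 | [Li+].[Li+].C=C([O-])c1cc(OC)c(OC)cc1[O-] | intermediate
4 | rac-3-hydroxy-1-(2-hydroxy-4,5-dimethoxyphenyl)pent-4-en-1-one (racemate) | C=CC(O)CC(=O)c1cc(OC)c(OC)cc1O | intermediate
5 | 5-amino-2-methoxyphenol | COc1ccc(N)cc1O | starting material
6 | 3-hydroxy-4-methoxybenzenediazonium hydrogensulfate | COc1ccc([N+]#N)cc1O.OS(=O)(=O)[O-] | intermediate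
7 | 5-iodo-2-methoxyphenol | COc1ccc(I)cc1O | intermediate
8 | 1-(2-hydroxy-4,5-dimethoxyphenyl)-5-(3-hydroxy-4-methoxyphenyl)pentane-1,3-dione | COc1ccc(CCC(=O)CC(=O)c2cc(OC)c(OC)cc2O)cc1O | intermediate
9 | 2-[2-(3-hydroxy-4-methoxyphenyl)ethyl]-6,7-dimethoxy-4H-chromen-4-one | COc1ccc(CCc2cc(=O)c3cc(OC)c(OC)cc3o2)cc1O | target

**Step count and risks**

Total step count: 3. Longest linear sequence: 2 steps (1 → 4 → 9, or 5 → 7 → 9).

Steps most likely to fail, riskiest first:

1. Step 3. What may go wrong: base-induced loss of water from the β-hydroxy ketone (E1cB dehydration, then oxa-Michael ring closure) may outrun the arylation, or β-hydride elimination toward the benzylic CH2 may stop the relay at the cinnamyl-type alcohol. The fallback sets out from 7 and 1 and builds the diketone by the classical acylation route. Heck reaction of 7 with methyl acrylate (Pd(OAc)2, P(o-tol)3, Et3N, MeCN, 80 °C) should give methyl (E)-3-(3-hydroxy-4-methoxyphenyl)prop-2-enoate F1. Hydrogenation (H2, 10% Pd/C, EtOAc, rt) should give methyl 3-(3-hydroxy-4-methoxyphenyl)propanoate F2. Crossed Claisen condensation of F2 with the dianion of 1 (LiHMDS, 4.5 equiv, THF, −78 °C → rt) should give diketone 8, where the route is rejoined; the acid stage of step 3 then gives 9.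

2. Step 1. What may go wrong: conjugate (1,4) addition of the dianion to acrolein and anionic oligomerisation of acrolein, or retro-aldol cleavage and dehydration of the lithium aldolate before the quench. The fallback sets out from 1 and avoids basic conditions. Double silylation (TMSOTf, 2.4 equiv, Et3N, CH2Cl2, 0 °C) should give {[1-(4,5-dimethoxy-2-(trimethylsilyloxy)phenyl)ethenyl]oxy}trimethylsilane F3. Mukaiyama aldol addition of F3 to acrolein (BF3·OEt2, CH2Cl2, −78 °C) with a desilylating work-up (1 M HCl, THF, 0 °C) should give 4, where the route is rejoined.

3. Step 2. What may go wrong: hydrolysis of the diazonium ion to the phenol and azo coupling onto the electron-rich ring during the iodide exchange, leading to tar. The fallback sets out from 5 and bypasses 7. Diazotisation in aqueous HBF4 (NaNO2, 0 °C) and filtration should give 3-hydroxy-4-methoxybenzenediazonium tetrafluoroborate F4. Base-free Heck–Matsuda coupling of F4 with 4 (Pd(OAc)2, MeOH, rt) should proceed through the same insertion and redox relay to diketone 8, where the route is rejoined; the acid stage of step 3 then gives 9.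

**Further compounds**

F1 | step 3 | methyl (E)-3-(3-hydroxy-4-methoxyphenyl)prop-2-enoate | COC(=O)/C=C/c1ccc(OC)c(O)c1
F2 | step 3 | methyl 3-(3-hydroxy-4-methoxyphenyl)propanoate | COC(=O)CCc1ccc(OC)c(O)c1
F3 | step 1 | {[1-(4,5-dimethoxy-2-(trimethylsilyloxy)phenyl)ethenyl]oxy}trimethylsilane | C=C(O[Si](C)(C)C)c1cc(OC)c(OC)cc1O[Si](C)(C)C
F4 | step 2 | 3-hydroxy-4-methoxybenzenediazonium tetrafluoroborate | COc1ccc([N+]#N)cc1O.F[B-](F)(F)F
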